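The leftover of the charge after the quench is what the epsilon flask can still turn into peaks. The protic impurity is the limiting reagent of that quench, charged at 5.00% of the starting material and reacting with it one to one. The balance therefore leaves an open share, the fraction of the charge not lost to quenched substrate once the protic impurity has reacted to the end, of 95.0%.

common to all: starting material 29 mM; protic impurity 1.45 mM

|  | temperature | remark | time |
|---|---|---|---|
| epsilon | 25 °C | the very flask that is asked about, followed so far |  |
| delta | 20 °C | run made earlier |  |
| flask | 25 °C |  | 1.0 h |

| run | time / min | target / % |
|---|---|---|
| epsilon | 2.50 | 6 |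
| epsilon | 8.00 | 16 |
| epsilon | 12.0 | 20 |
| epsilon | 20.0 | 25 |
| epsilon | 30.0 | 21 |
| epsilon | 40.0 | 23 |
| delta | 2.50 | 2 |
| delta | 8.00 | 11 |
| delta | 12.0 | 18 |
| delta | 20.0 | 23 |
| delta | 30.0 | 24 |
| delta | 40.0 | 23 |

(standard deviation of a reading: 2 percentage points)

- removed target is counted in
- candidate steps: starting material <-> intermediate A; intermediate A <-> intermediate B; intermediate A <-> intermediate C; intermediate C -> target; intermediate B -> side product; starting material + protic impurity -> quenched substrate; target <-> isomer of the product
- additions bring no volume worth counting

- cedar: at 1.0 h raise the temperature by 20 K, then wait 30 min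
- ash: change nothing and wait 30 min more
- maple: at 1.0 h add starting material, 50.0% of the amount charged, then wait 30 min
- alder: at 1.0 h take out 90% of the target then present, then wait 30 min

1. target, in percent of the starting material first charged, at 1.0 h
2. the option that brings most further target ("none" if no option brings more than 2 percentage points) (cedar / ash / maple / alder / none)
3. target present, with what was taken out counted in, in percent of the starting material first charged, after cedar
4. target present, with what was taken out counted in, in percent of the starting material first charged, after ash

The target readings of the epsilon flask show no clear change from 20.0 min on: its last 3 readings average 23.0%, and those of the delta run average 23.3%, equal within the scatter of 2 percentage points, so a slow drift cannot be read from them. Target is the one species read, so 72 points of the open share is an unread remainder, and the readings do not show how it divides between side product and isomer of the product. At 1.0 h the epsilon flask should hold about 23.0% of target, and about the same after ash. Until that sample the epsilon flask stays untouched, so that its readings still describe it. Fresh starting material of 50.0%, meeting no protic impurity and giving the same yield on its open share, is reckoned to bring 12.1% of the first charge. The unread remainder is larger than that, so an option that reaches it would beat a top-up, but the readings do not show that one can. This note therefore picks no option.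

The forecast gives 23% at 1.0 h, 23% after ash and 23% after cedar and picks maple, holding that “Waiting or heating then adds almost nothing”.

The epsilon flask gives 19.8% at 1.0 h, 19.5% after ash and 46.6% after cedar, the best option with a gain of 27 points.

    starting material ⇌ intermediate A (K = 0.480, k = 0.00223 s⁻¹, Ea = 84.0 kJ mol⁻¹, ΔH = −16.0 kJ mol⁻¹)
    intermediate A ⇌ intermediate B (K = 0.460, k = 0.00141 s⁻¹, Ea = 98.0 kJ mol⁻¹, ΔH = −26.0 kJ mol⁻¹)
    intermediate A ⇌ intermediate C (K = 37.9, k = 0.00512 s⁻¹, Ea = 77.0 kJ mol⁻¹, ΔH = −37.0 kJ mol⁻¹)
    intermediate C → target (k = 0.0278 s⁻¹, Ea = 80.0 kJ mol⁻¹)
    intermediate B → side product (k = 0.0765 s⁻¹, Ea = 82.0 kJ mol⁻¹)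
    starting material + protic impurity → quenched substrate (k = 13.7 M⁻¹ s⁻¹, Ea = 51.0 kJ mol⁻¹)
    target ⇌ isomer of the product (K = 2.85, k = 0.00215 s⁻¹, Ea = 92.0 kJ mol⁻¹, ΔH = −61.0 kJ mol⁻¹)
    (constants at 25 °C)

The open share less target leaves 75 points in the epsilon flask at 60.0 min, where isomer of the product stands at 54.0%, side product at 19.6% and starting material at 1.21%. A neighbouring flask with the same charge, kept at 50 °C, holds 5.00% of quenched substrate at 60.0 min, the same as the epsilon flask, but 45.4% of target. Its open share less target leaves 50 points, and that flask holds 30.3% of side product and 19.3% of isomer of the product.

All runs were generated by integration for an exercise, and the scatter is random.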